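## Retrosynthetic overview

- Numbering: ring C1 (CHOAc), C2 (CH2), C3 (CHBr), C4 (CMe2), C5 (=CH), C6 (=C); side chain C7 (CHBr), C8 (CH2Cl). The strategy rests on the C1–C6(=C5)–C7 array: with C7 as a ketone it is a β-hydroxy α-alkylidene ketone, a formal Morita–Baylis–Hillman adduct with its alkene inside the ring, and C5 sits on the quaternary C4.
- Halogens are installed late, each by inversion of a carbinol: C7–Br from a (7R)-chlorohydrin made from the acetyl group, and C3–Br from the (3R)-carbinol before C7 and C8 are halogenated. C1–OAc comes from Mitsunobu inversion.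
- The only ring is closed at C1–C6 by copper hydride reductive aldol cyclisation of an acyclic ynone aldehyde (C1 aldehyde, C3 silyl ether, C5≡C6–C7(=O)CH3).
- The ynone aldehyde comes from an asymmetric Mukaiyama aldol (sets C3), alkyne homologation at C5, acylation at C6 and unmasking of C1.

Key step: step 9

Assumption: the cyclisation is taken to give the 1,3-cis alcohol (C1–OH cis to C3–OSi); the trans epimer would be acetylated with retention and gives the same acetate, so the route does not depend on this sense.

## Route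

Step 1
Reactants: 1 3-[(4-methoxybenzyl)oxy]propanal; 2 1-methoxy-2-methyl-1-(trimethylsilyloxy)prop-1-ene
Product: 4 methyl (3R)-3-hydroxy-5-[(4-methoxybenzyl)oxy]-2,2-dimethylpentanoate, via O-trimethylsilyl aldol adduct 3 (not isolated)
Conditions: N-tosyl-L-valine, BH3·THF, CH2Cl2, 0 °C to rt; then 1 and 2, −78 °C; pH 7 buffer, then 1 M HCl/THF
Reagents that add atoms: none
Why: Kiyooka-type asymmetric Mukaiyama aldol in which the valine-derived oxazaborolidinone activates the aldehyde and shields one face, so the ketene acetal should add to give the (3R)-alcohol (the D-valine promoter would give the antipode), and the acidic work-up cleaves any silyl ether 3.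

Step 2
Reactants: 4 methyl (3R)-3-hydroxy-5-[(4-methoxybenzyl)oxy]-2,2-dimethylpentanoate
Product: 5 methyl (3R)-3-(tert-butyldimethylsilyloxy)-5-[(4-methoxybenzyl)oxy]-2,2-dimethylpentanoate
Conditions: TBSOTf, 2,6-lutidine, CH2Cl2, 0 °C
Reagents that add atoms: tert-butyldimethylsilyl trifluoromethanesulfonate, CC(C)(C)[Si](C)(C)OS(=O)(=O)C(F)(F)F
Why: Silyl triflate silylation is the standard way to protect a hindered secondary alcohol next to a quaternary carbon, and the silyl ether blocks retro-aldol cleavage in the following steps.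

Step 3
Reactants: 5 methyl (3R)-3-(tert-butyldimethylsilyloxy)-5-[(4-methoxybenzyl)oxy]-2,2-dimethylpentanoate
Product: 6 (3R)-3-(tert-butyldimethylsilyloxy)-5-[(4-methoxybenzyl)oxy]-2,2-dimethylpentan-1-ol
Conditions: i-Bu2AlH (2.5 equiv), CH2Cl2, −78 to 0 °C; aq. KNaC4H4O6 (potassium sodium tartrate)
Reagents that add atoms: none
Why: Full hydride reduction of the α-quaternary ester to the primary alcohol is more dependable than trying to stop at the aldehyde.

Step 4
Reactants: 6 (3R)-3-(tert-butyldimethylsilyloxy)-5-[(4-methoxybenzyl)oxy]-2,2-dimethylpentan-1-ol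
Product: 7 (3R)-3-(tert-butyldimethylsilyloxy)-5-[(4-methoxybenzyl)oxy]-2,2-dimethylpentanal
Conditions: Dess–Martin periodinane, NaHCO3, CH2Cl2, 0 °C to rt
Reagents that add atoms: none
Why: Buffered Dess–Martin oxidation of the neopentyl primary alcohol gives a non-enolisable aldehyde and leaves the silyl and 4-methoxybenzyl ethers untouched.

Step 5
Reactants: 7 (3R)-3-(tert-butyldimethylsilyloxy)-5-[(4-methoxybenzyl)oxy]-2,2-dimethylpentanal
Product: 8 tert-butyl({(3R)-1-[(4-methoxybenzyl)oxy]-4,4-dimethylhex-5-yn-3-yl}oxy)dimethylsilane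
Conditions: dimethyl (1-diazo-2-oxopropyl)phosphonate, K2CO3, MeOH, 0 °C to rt
Reagents that add atoms: dimethyl (1-diazo-2-oxopropyl)phosphonate, CC(=O)C(=[N+]=[N-])P(=O)(OC)OC
Why: Ohira–Bestmann (Seyferth–Gilbert) homologation works well on aldehydes without an α-hydrogen, so the mild carbonate conditions should give the terminal alkyne without epimerisation or elimination.

Step 6
Reactants: 8 tert-butyl({(3R)-1-[(4-methoxybenzyl)oxy]-4,4-dimethylhex-5-yn-3-yl}oxy)dimethylsilane; 9 N-methoxy-N-methylacetamide
Product: 12 (6R)-6-(tert-butyldimethylsilyloxy)-8-[(4-methoxybenzyl)oxy]-5,5-dimethyloct-3-yn-2-one, via lithium acetylide 10 (not isolated), via lithium hemiaminal adduct 11 (not isolated)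
Conditions: n-BuLi, THF, −78 °C; then 9, −78 to −20 °C; inverse quench into cold 1 M HCl/Et2O
Reagents that add atoms: none
Why: Weinreb ketone synthesis, in which the chelated adduct 11 persists until the quench so the acetylide adds only once, and the acidic inverse quench protonates the released amine before it can add to the ynone.

Step 7
Reactants: 12 (6R)-6-(tert-butyldimethylsilyloxy)-8-[(4-methoxybenzyl)oxy]-5,5-dimethyloct-3-yn-2-one
Product: 13 (6R)-6-(tert-butyldimethylsilyloxy)-8-hydroxy-5,5-dimethyloct-3-yn-2-one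
Conditions: DDQ, CH2Cl2/pH 7 phosphate buffer (10:1), 0 °C
Reagents that add atoms: none
Why: Oxidative cleavage of the 4-methoxybenzyl ether by DDQ under buffered neutral conditions spares the silyl ether and the ynone, and the hydroxy ynone is carried on at once so that oxa-Michael closure onto C5 has no time to occur.

Step 8
Reactants: 13 (6R)-6-(tert-butyldimethylsilyloxy)-8-hydroxy-5,5-dimethyloct-3-yn-2-one
Product: 14 (3R)-3-(tert-butyldimethylsilyloxy)-4,4-dimethyl-7-oxooct-5-ynal
Conditions: Dess–Martin periodinane, NaHCO3, CH2Cl2, 0 °C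
Reagents that add atoms: none
Why: Buffered Dess–Martin oxidation should give the β-silyloxy aldehyde without β-elimination and without touching the ynone.

Step 9
Reactants: 14 (3R)-3-(tert-butyldimethylsilyloxy)-4,4-dimethyl-7-oxooct-5-ynal
Product: 17 1-[(4R,6S)-4-(tert-butyldimethylsilyloxy)-6-hydroxy-3,3-dimethylcyclohex-1-en-1-yl]ethan-1-one, via copper allenolate 15 (not isolated), via copper aldolate 16 (not isolated)
Conditions: [(Ph3P)CuH]6 (0.18 equiv of hexamer, about 1.1 equiv of hydride), degassed toluene, −40 to 0 °C; aq. NH4Cl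
Reagents that add atoms: none
Why: The monovalent copper hydride transfers hydride to the ynone β-carbon C5 to give copper allenolate 15, whose α-carbon C6 adds to the tethered aldehyde C1 to give copper aldolate 16, protonated on work-up; this is the copper hydride reductive aldol cyclisation of alkynones, which gives the β-hydroxy enone that an intramolecular Morita–Baylis–Hillman reaction would give. The six-membered ring closes in a 6-(enolexo)-exo-trig mode: the allenolate reacts at C6 in the plane of the C5 substituents, and the C2–C3–C4 tether can reach C6 only on the side of C4, so C1 ends cis to C4 across the new C5=C6 bond. The new stereocentre C1 is controlled by C3: a chair-like, copper-bridged transition state with the silyloxy group equatorial and the aldehyde oxygen turned toward the enolate oxygen should give the 1,3-cis (1S) alcohol. The step needs the ynone to be reduced before the aldehyde and only once: this reagent reduces conjugated acceptors much faster than isolated aldehydes, about one hydride equivalent is used at low temperature, and the quaternary C4 shields C5 of the product enone from a second conjugate reduction. The same quaternary centre would stop phosphine or amine Morita–Baylis–Hillman catalysts, whereas hydride is small enough to reach C5 of the linear alkyne. Either C1 epimer can be converted into the acetate of step 10, one by inversion and the other by retention.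

Step 10
Reactants: 17 1-[(4R,6S)-4-(tert-butyldimethylsilyloxy)-6-hydroxy-3,3-dimethylcyclohex-1-en-1-yl]ethan-1-one
Product: 18 (1R,5R)-2-acetyl-5-(tert-butyldimethylsilyloxy)-4,4-dimethylcyclohex-2-en-1-yl acetate
Conditions: PPh3, DIAD, AcOH, THF, 0 °C to rt
Reagents that add atoms: acetic acid, CC(=O)O
Why: Mitsunobu reaction in which acetate displaces the activated allylic oxygen at C1 with inversion to give the (1R)-acetate trans to the C3 silyl ether, while allylic transposition through attack at C5 is blocked by the adjacent quaternary C4.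

Step 11
Reactants: 18 (1R,5R)-2-acetyl-5-(tert-butyldimethylsilyloxy)-4,4-dimethylcyclohex-2-en-1-yl acetate
Product: 19 (1R,5R)-2-acetyl-5-hydroxy-4,4-dimethylcyclohex-2-en-1-yl acetate
Conditions: 48% aq. HF, MeCN, 0 °C to rt
Reagents that add atoms: none
Why: Acidic fluoride cleaves the hindered secondary silyl ether while the acetate and enone survive, and the trans-1,3 arrangement rules out acetyl migration to the freed hydroxyl.

Step 12
Reactants: 19 (1R,5R)-2-acetyl-5-hydroxy-4,4-dimethylcyclohex-2-en-1-yl acetate
Product: 20 (1R,5S)-2-acetyl-5-bromo-4,4-dimethylcyclohex-2-en-1-yl acetate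
Conditions: CBr4, (n-C8H17)3P, 1-methylcyclohexene, toluene, 70 °C
Reagents that add atoms: carbon tetrabromide, BrC(Br)(Br)Br
Why: Appel bromination with trioctylphosphine, a protocol used for hindered secondary ring alcohols, should displace the activated oxygen at C3 by bromide with inversion to give the (S)-bromide cis to the acetate, and it is placed here because this hindered bromide survives the later steps whereas a C7 allylic bromide would not survive these conditions.

Step 13
Reactants: 20 (1R,5S)-2-acetyl-5-bromo-4,4-dimethylcyclohex-2-en-1-yl acetate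
Product: 22 (1R,5S)-5-bromo-2-(chloroacetyl)-4,4-dimethylcyclohex-2-en-1-yl acetate, via trimethylsilyl dienol ether 21 (not isolated)
Conditions: TMSOTf, Et3N, CH2Cl2, −20 to 0 °C; then NCS, THF, 0 °C
Reagents that add atoms: N-chlorosuccinimide, ClN1C(=O)CCC1=O
Why: Soft enolisation of the methyl ketone (its only enolisable position, C4 being quaternary) and electrophilic chlorination of silyl dienol ether 21 at its terminal carbon avoid a lithium enolate that could attack the neighbouring acetate.

Step 14
Reactants: 22 (1R,5S)-5-bromo-2-(chloroacetyl)-4,4-dimethylcyclohex-2-en-1-yl acetate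
Product: 23 (1R,5S)-5-bromo-2-[(1R)-2-chloro-1-hydroxyethyl]-4,4-dimethylcyclohex-2-en-1-yl acetate
Conditions: (R)-2-methyl-CBS-oxazaborolidine (0.5 equiv), catecholborane, toluene, −78 °C; MeOH quench, neutral work-up
Reagents that add atoms: none
Why: Corey–Bakshi–Shibata reduction in which the (R)-oxazaborolidine treats the cyclohexenyl group as the large and the chloromethyl group as the small substituent, which should give the (R)-chlorohydrin by reagent control, while catecholborane at low temperature leaves the hindered alkene alone.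

Step 15
Reactants: 23 (1R,5S)-5-bromo-2-[(1R)-2-chloro-1-hydroxyethyl]-4,4-dimethylcyclohex-2-en-1-yl acetate
Product: 24 (1R,5S)-5-bromo-2-[(1S)-1-bromo-2-chloroethyl]-4,4-dimethylcyclohex-2-en-1-yl acetate
Conditions: CBr4, PPh3, CH2Cl2, 0 °C
Reagents that add atoms: carbon tetrabromide, BrC(Br)(Br)Br
Why: Appel bromination should replace the activated allylic oxygen at C7 by bromide with inversion to give the (S)-bromide, since allylic transposition through C5 is blocked by C4, ionisation is disfavoured by the adjacent chloromethyl group, and the phosphine does not touch the hindered C3 bromide at 0 °C.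

## Compound list

1 | 3-[(4-methoxybenzyl)oxy]propanal | COc1ccc(COCCC=O)cc1 | starting material
2 | 1-methoxy-2-methyl-1-(trimethylsilyloxy)prop-1-ene | COC(O[Si](C)(C)C)=C(C)C | starting material
3 | methyl (3R)-5-[(4-methoxybenzyl)oxy]-2,2-dimethyl-3-(trimethylsilyloxy)pentanoate | COC(=O)C(C)(C)[C@H](O[Si](C)(C)C)CCOCc1ccc(OC)cc1 | intermediate
4 | methyl (3R)-3-hydroxy-5-[(4-methoxybenzyl)oxy]-2,2-dimethylpentanoate | COC(=O)C(C)(C)[C@H](O)CCOCc1ccc(OC)cc1 | intermediate
5 | methyl (3R)-3-(tert-butyldimethylsilyloxy)-5-[(4-methoxybenzyl)oxy]-2,2-dimethylpentanoate | COC(=O)C(C)(C)[C@H](O[Si](C)(C)C(C)(C)C)CCOCc1ccc(OC)cc1 | intermediate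
6 | (3R)-3-(tert-butyldimethylsilyloxy)-5-[(4-methoxybenzyl)oxy]-2,2-dimethylpentan-1-ol | OCC(C)(C)[C@H](O[Si](C)(C)C(C)(C)C)CCOCc1ccc(OC)cc1 | intermediate
7 | (3R)-3-(tert-butyldimethylsilyloxy)-5-[(4-methoxybenzyl)oxy]-2,2-dimethylpentanal | O=CC(C)(C)[C@H](O[Si](C)(C)C(C)(C)C)CCOCc1ccc(OC)cc1 | intermediate
8 | tert-butyl({(3R)-1-[(4-methoxybenzyl)oxy]-4,4-dimethylhex-5-yn-3-yl}oxy)dimethylsilane | C#CC(C)(C)[C@H](O[Si](C)(C)C(C)(C)C)CCOCc1ccc(OC)cc1 | intermediate
9 | N-methoxy-N-methylacetamide | CON(C)C(C)=O | starting material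
10 | lithium acetylide of 8 | [Li]C#CC(C)(C)[C@H](O[Si](C)(C)C(C)(C)C)CCOCc1ccc(OC)cc1 | intermediate
11 | lithium hemiaminal adduct of 10 and 9 (carbinol centre undefined) | [Li]OC(C)(N(C)OC)C#CC(C)(C)[C@H](O[Si](C)(C)C(C)(C)C)CCOCc1ccc(OC)cc1 | intermediate
12 | (6R)-6-(tert-butyldimethylsilyloxy)-8-[(4-methoxybenzyl)oxy]-5,5-dimethyloct-3-yn-2-one | CC(=O)C#CC(C)(C)[C@H](O[Si](C)(C)C(C)(C)C)CCOCc1ccc(OC)cc1 | intermediate
13 | (6R)-6-(tert-butyldimethylsilyloxy)-8-hydroxy-5,5-dimethyloct-3-yn-2-one | CC(=O)C#CC(C)(C)[C@H](O[Si](C)(C)C(C)(C)C)CCO | intermediate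
14 | (3R)-3-(tert-butyldimethylsilyloxy)-4,4-dimethyl-7-oxooct-5-ynal | O=CC[C@@H](O[Si](C)(C)C(C)(C)C)C(C)(C)C#CC(C)=O | intermediate
15 | monovalent copper allenolate from hydride addition to C5 of 14 (phosphine ligand omitted) | O=CC[C@@H](O[Si](C)(C)C(C)(C)C)C(C)(C)C=C=C(C)O[Cu] | intermediate
16 | monovalent copper aldolate of 17 (phosphine ligand omitted) | [Cu]O[C@H]1C[C@@H](O[Si](C)(C)C(C)(C)C)C(C)(C)C=C1C(C)=O | intermediate
17 | 1-[(4R,6S)-4-(tert-butyldimethylsilyloxy)-6-hydroxy-3,3-dimethylcyclohex-1-en-1-yl]ethan-1-one | O[C@H]1C[C@@H](O[Si](C)(C)C(C)(C)C)C(C)(C)C=C1C(C)=O | intermediate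
18 | (1R,5R)-2-acetyl-5-(tert-butyldimethylsilyloxy)-4,4-dimethylcyclohex-2-en-1-yl acetate | CC(=O)O[C@@H]1C[C@@H](O[Si](C)(C)C(C)(C)C)C(C)(C)C=C1C(C)=O | intermediate
19 | (1R,5R)-2-acetyl-5-hydroxy-4,4-dimethylcyclohex-2-en-1-yl acetate | CC(=O)O[C@@H]1C[C@@H](O)C(C)(C)C=C1C(C)=O | intermediate
20 | (1R,5S)-2-acetyl-5-bromo-4,4-dimethylcyclohex-2-en-1-yl acetate | CC(=O)O[C@@H]1C[C@H](Br)C(C)(C)C=C1C(C)=O | intermediate
21 | (1R,5S)-5-bromo-4,4-dimethyl-2-[1-(trimethylsilyloxy)ethenyl]cyclohex-2-en-1-yl acetate | CC(=O)O[C@@H]1C[C@H](Br)C(C)(C)C=C1C(=C)O[Si](C)(C)C | intermediate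
22 | (1R,5S)-5-bromo-2-(chloroacetyl)-4,4-dimethylcyclohex-2-en-1-yl acetate | CC(=O)O[C@@H]1C[C@H](Br)C(C)(C)C=C1C(=O)CCl | intermediate
23 | (1R,5S)-5-bromo-2-[(1R)-2-chloro-1-hydroxyethyl]-4,4-dimethylcyclohex-2-en-1-yl acetate | CC(=O)O[C@@H]1C[C@H](Br)C(C)(C)C=C1[C@@H](O)CCl | intermediate
24 | (1R,5S)-5-bromo-2-[(1S)-1-bromo-2-chloroethyl]-4,4-dimethylcyclohex-2-en-1-yl acetate | CC(=O)O[C@@H]1C[C@H](Br)C(C)(C)C=C1[C@H](Br)CCl | target

## Step count and risks

Total step count: 15. Longest linear sequence: 15 steps (1 and 2 to 24).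

Steps most likely to fail:

**Step 9 (key step).** Hydride delivery to the alkyne carbon C5 next to the quaternary centre may be slower than 1,2-reduction of the aldehyde. The allenolate may be protonated instead of closing the ring. The facial selectivity at C1 may be poor.

Fallback (intermolecular Morita–Baylis–Hillman reaction, then ring-closing metathesis that forms C5=C6 last): it sets out from 7 and comes back at 17, and for the C1 epimer at 18.
- Wittig methylenation of 7 (Ph3P=CH2 from Ph3PCH3Br and KOt-Bu, THF, 0 °C) should give tert-butyl({(3R)-1-[(4-methoxybenzyl)oxy]-4,4-dimethylhex-5-en-3-yl}oxy)dimethylsilane F1.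
- DDQ in buffered CH2Cl2 should give (3R)-3-(tert-butyldimethylsilyloxy)-4,4-dimethylhex-5-en-1-ol F2.
- Dess–Martin oxidation should give (3R)-3-(tert-butyldimethylsilyloxy)-4,4-dimethylhex-5-enal F3.
- DABCO-catalysed Morita–Baylis–Hillman reaction of F3 with methyl vinyl ketone should give (6R)-6-(tert-butyldimethylsilyloxy)-4-hydroxy-7,7-dimethyl-3-methylidenenon-8-en-2-one F4 as both carbinol epimers.
- Ring-closing metathesis with the second-generation Hoveyda–Grubbs catalyst (toluene, 80 °C) should close the trisubstituted C5=C6 bond and give 17 together with 1-[(4R,6R)-4-(tert-butyldimethylsilyloxy)-6-hydroxy-3,3-dimethylcyclohex-1-en-1-yl]ethan-1-one F5, separated by chromatography.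
- 17 continues with step 10; F5 is acetylated with retention (Ac2O, DMAP, pyridine) to the same acetate 18.

**Step 12.** Substitution at C3, next to the quaternary C4, is a slow neopentyl-type displacement. It may be outrun by elimination toward C2, by ionisation followed by a 1,2-methyl shift from C4, by backside participation of the trans C1 acetate, or by attack of the phosphine on the enone acetate.

Fallback (a discrete sulfonate and a soluble bromide in place of redox condensation): it sets out from 19 and comes back at 20.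
- Tf2O and pyridine in CH2Cl2 at −40 °C should give (1R,5R)-2-acetyl-4,4-dimethyl-5-[(trifluoromethanesulfonyl)oxy]cyclohex-2-en-1-yl acetate F6.
- F6 is treated without purification with Bu4NBr in toluene from −20 °C upward. The much better leaving group lets the displacement with inversion run cold in a non-ionising solvent, where substitution should compete best with rearrangement.

**Step 15.** Configuration at C7 may be lost by ionisation of the activated allylic alcohol, by participation of the C1 acetate or the C8 chloride, or material may be lost by elimination toward C8.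

Fallback (two-stage activation and displacement with an isolated intermediate): it sets out from 23 and comes back at 24.
- MsCl and Et3N in CH2Cl2 at −20 °C should give (1R,5S)-5-bromo-2-[(1R)-2-chloro-1-(methanesulfonyloxy)ethyl]-4,4-dimethylcyclohex-2-en-1-yl acetate F7.
- F7 is displaced with inversion by excess LiBr in THF/acetone at 0 °C, where the high bromide concentration favours direct substitution over ionisation.

## Further compounds

F1 | step 9 | tert-butyl({(3R)-1-[(4-methoxybenzyl)oxy]-4,4-dimethylhex-5-en-3-yl}oxy)dimethylsilane | C=CC(C)(C)[C@H](O[Si](C)(C)C(C)(C)C)CCOCc1ccc(OC)cc1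
F2 | step 9 | (3R)-3-(tert-butyldimethylsilyloxy)-4,4-dimethylhex-5-en-1-ol | C=CC(C)(C)[C@H](O[Si](C)(C)C(C)(C)C)CCO
F3 | step 9 | (3R)-3-(tert-butyldimethylsilyloxy)-4,4-dimethylhex-5-enal | C=CC(C)(C)[C@H](O[Si](C)(C)C(C)(C)C)CC=O
F4 | step 9 | (6R)-6-(tert-butyldimethylsilyloxy)-4-hydroxy-7,7-dimethyl-3-methylidenenon-8-en-2-one (both C4 epimers) | CC(=O)C(=C)C(O)C[C@@H](O[Si](C)(C)C(C)(C)C)C(C)(C)C=C
F5 | step 9 | 1-[(4R,6R)-4-(tert-butyldimethylsilyloxy)-6-hydroxy-3,3-dimethylcyclohex-1-en-1-yl]ethan-1-one | O[C@@H]1C[C@@H](O[Si](C)(C)C(C)(C)C)C(C)(C)C=C1C(C)=O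
F6 | step 12 | (1R,5R)-2-acetyl-4,4-dimethyl-5-[(trifluoromethanesulfonyl)oxy]cyclohex-2-en-1-yl acetate | CC(=O)O[C@@H]1C[C@@H](OS(=O)(=O)C(F)(F)F)C(C)(C)C=C1C(C)=O
F7 | step 15 | (1R,5S)-5-bromo-2-[(1R)-2-chloro-1-(methanesulfonyloxy)ethyl]-4,4-dimethylcyclohex-2-en-1-yl acetate | CC(=O)O[C@@H]1C[C@H](Br)C(C)(C)C=C1[C@@H](OS(C)(=O)=O)CCl
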